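All runs come from a simulation from invented constants, noise included.

If you must rank these flasks before running them, what do you write first?

all flasks: free catalyst 10 µM; impurity 6.9 µM

|  | substrate | reagent | remark | time |
|---|---|---|---|---|
| Monday's | 0.010 M | 7 mM | run made earlier |  |
| Sunday's | 0.0067 M | 7 mM | run made earlier |  |
| Wednesday's | 0.015 M | 7 mM | run made earlier |  |
| blue | 0.010 M | 7.00 mM | one stirred flow tank at steady state, fed with the mixture as stated, mean residence time 50.0 h |  |
| teal | 0.010 M | 7.00 mM | a single well-mixed tank run continuously and read at steady state, 5.0 h in it on average |  |
| grey | 0.010 M (fed, over 4.00 h) | 7.00 mM | a stirred flask in which substrate is dosed at a steady rate over 4.00 h without added volume, worked up at 5.0 h | 5.0 h |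
| violet | 0.010 M | 7.00 mM | everything together in a closed stirred flask, run for 5.0 h | 5.0 h |

| run | time / h | product / % |
|---|---|---|
| Monday's | 0.417 | 4.3 |
| Monday's | 1.33 | 8.1 |
| Monday's | 2.50 | 15.4 |
| Monday's | 4.00 | 22.5 |
| Monday's | 5.00 | 26.6 |
| Sunday's | 0.833 | 8.5 |
| Sunday's | 1.50 | 13.8 |
| Sunday's | 2.50 | 20.6 |
| Sunday's | 3.00 | 24.4 |
| Sunday's | 4.00 | 29.7 |
| Wednesday's | 0.333 | 2.3 |
| Wednesday's | 0.667 | 4.0 |
| Wednesday's | 1.00 | 4.7 |
| Wednesday's | 2.00 | 8.9 |
| Wednesday's | 4.00 | 17.0 |

(readings scatter by 0.5 percentage points)

- the stated concentrations are those of everything mixed, before any reaction; amounts are the same in each set-up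
- steps thought possible: substrate + catalyst intermediate A -> catalyst intermediate B; free catalyst + impurity -> spent catalyst; catalyst intermediate C -> free catalyst + product; reagent + free catalyst <-> catalyst intermediate A; catalyst intermediate B <-> catalyst intermediate C
- the feed brings no volume worth counting
- the earlier runs were made in a closed, stirred flask

- the set-up with the highest amount of product at the outlet or at the end, in percent of the substrate put in ("none" if the first two lie within 2 percentage points) (blue / teal / grey / violet / none)
- amount of product at the outlet or at the end, in percent of the substrate put in, blue
- amount of product at the outlet or at the end, in percent of the substrate put in, teal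
- amount of product at the outlet or at the end, in percent of the substrate put in, grey
- amount of product at the outlet or at the end, in percent of the substrate put in, violet

The balance of the reagent, because its 7.00 mM stands against 0.010 M of substrate, which makes it the limiting reagent. On the listed steps, one turn of the catalyst takes up one reagent and one substrate and gives one product, so product made equals reagent gone, apart from the reagent still bound in the catalyst intermediates. Hence Y_max = 70.0%, the yield ceiling: charged reagent over charged substrate, the share of the substrate the reagent can pay for.

Does the impurity not stop the round first?

It takes catalyst one for one, which leaves 3.10 µM out of its reach, and Monday's product is still rising at its last reading.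

How fast is the climb?

Violet has Monday's recipe, so I put it at 26.6%, which is 0.532 mM h⁻¹ on average. Grey doses its substrate over 4.00 h, and less substrate made less product: Sunday's run reached 1.99 mM at 4.00 h, Wednesday's 2.55 mM at 4.00 h. So I place grey below violet, without a figure.

And the tanks?

Suppose the rate is k′R, with R the reagent concentration and k′ a first-order constant. Monday's average rate over the average of R's start and end values gives k′ = 0.0938 h⁻¹. The reagent balance of a tank with mean residence time τ then gives a yield of Y_max times k′τ over one plus k′τ. That is 57.7% for blue and 22.4% for teal, so I choose blue.

But every run had the same reagent charge. Where is k′ from?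

Its value comes from Monday's run, but the first-order form is an assumption, so the gap below the ceiling is a guess. The ceiling itself uses no rate.

The forecast chose blue, with 64% for blue, more than my 57.7%, 26.3% for teal, 19.5% for grey and 26.6% for violet, reasoning that “the long residence time drives conversion until the reagent” runs short.

The simulation gives 61.9% for blue, 24.5% for teal, 20.0% for grey and 26.6% for violet, so the best is blue.

    substrate + catalyst intermediate A → catalyst intermediate B (k = 35.0 M⁻¹ s⁻¹)
    free catalyst + impurity → spent catalyst (k = 870 M⁻¹ s⁻¹)
    catalyst intermediate C → free catalyst + product (k = 0.250 s⁻¹)
    reagent + free catalyst ⇌ catalyst intermediate A (K = 270 M⁻¹, k = 33.0 M⁻¹ s⁻¹)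
    catalyst intermediate B ⇌ catalyst intermediate C (K = 1.30, k = 0.220 s⁻¹)

Blue stands 8.1 percentage points under the ceiling. A neighbour of violet is charged with 25.0 µM of free catalyst, all else held. Catalyst does not enter the reagent balance, so its ceiling stays 70.0%. The catalyst beyond the impurity is now 18.1 µM against 3.10 µM, and scaling violet's yield by that ratio asks for 156%, more than the ceiling. The neighbour gives 68.6% at 5.00 h, with 31.4% of the substrate and 2.05% of the reagent left.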